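The constants used here were drawn at random within sensible limits; the rest is arithmetic.

A charge of 4.0 mM of spent carrier has to serve 0.20 M of substrate, 50.0 times as much, so the flask depends on how readily its carrier returns fresh.

    spent carrier + salt in the second phase ⇌ fresh carrier + spent salt in the second phase (K1 = 0.069, k1 = 214 M⁻¹ s⁻¹)
    substrate + fresh carrier → target + spent carrier (k2 = 4.40 M⁻¹ s⁻¹)
    crystals ⇌ target, rate k3*(cs3 - [target]) while solid is left; crystals form when [target] > cs3 (cs3 = 0.073 M, k3 = 0.374 s⁻¹)

substrate 0.20 M; salt in the second phase 0.500 M; spent carrier 4.0 mM; time 20 s; volume of the second phase over the first 2.0

- what is said of target includes crystals
- in the second phase: salt in the second phase, spent salt in the second phase; everything else is in the first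
- charges count per volume of the first phase; a concentration in a rate is the amount of a species over the volume of its own phase; every rate counts per litre of the first phase
- crystals is a solid; its amount is given per volume of the solution
- run time (flask): 20 s

- target and crystals together at 20 s, in percent of the substrate charged
- the change that raises the amount of target and crystals together at 20 s, in percent of the substrate charged most ("none" if none brings more than 2 percentage points) (summer / noon / dawn / none)
- amount of target and crystals together at 20 s, in percent of the substrate charged, after summer

- summer: doubling the dissolution coefficient of step 3, all else as stated
- noon: doubling the solubility in step 3, all else as stated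
- dawn: doubling the amount of salt in the second phase, all else as stated

In the flask the exchange has the pseudo-first-order constant k1[salt] = 53.5 s⁻¹, with the salt at 0.250 M in its own phase. Fresh carrier is used with k2[substrate] = 0.880 s⁻¹, so the exchange runs much faster and stays near its equilibrium. The bench rule takes the carrier as fresh and multiplies the starting rate, 0.00352 M s⁻¹, by the time, which gives 35.2% of the substrate.

That rule has a border. Each turnover leaves spent salt in the second phase, and at equilibrium [fresh carrier]/[spent carrier] = K1[salt]/[spent salt], where the phase volume cancels. Counting spent salt as target made, which sets aside the fresh carrier's own share of at most 4.0 mM, the brake amount is the target per litre of first phase at which the exchange leaves half of the carrier fresh, K1 times the salt charge: 0.0345 M. Call x the rule's amount of target over Pb: the rule serves while x stays well below one, but in this flask x is 2.04 at the end of the run, and by this reckoning it reaches one at 9.80 s.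

The correction multiplies the starting rate by Pb/(Pb + [target]). With substrate and salt held at their charges, integration gives [target] = Pb(√(1 + 2x) − 1), or 21.6%. That target stays below the solubility, so this reckoning forms no crystals and summer leaves 21.6%. Dawn doubles Pb and gives 25.7%, so the choice is dawn.

The forecast gives 19.4% (from 18.5% to 20.5%), dawn, and 19.4% after summer, holding that “Crystals only hold target that has already formed”.

The simulation gives 18.8%, dawn with a gain of 3.4 percentage points, and 18.8% after summer, so the reckoning stands 2.8 points high. At 20.0 s the flask's target is 1.09 times Pb; the brake then predicts 47.9% fresh carrier, and the flask holds 44.4%. The exchange's way back is part of the reason for the low figure, together with reading now rather than ten times later: without that way back the flask gives 29.3% rather than 18.8%, and at 200 s it gives 62.2%.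

Read at 5.0 s, the same flask has x = 0.510, and the brake gives 7.27%; the computed result is 6.52%.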